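**Retrosynthetic overview**

1. The plan rests on the aldol triad in the six-membered ring of the cis-fused 3a,7a-dimethylhydrindan-4-one core: ketone C4, its α-methine C5 (carrying the hydroxyisobutyl arm) and the tertiary carbinol C6. Cutting the C5–C6 bond leads to keto-enone 29, so the cyclohexanone is the last ring formed.
2. 29 comes from δ-lactone 22 by addition of the (E)-vinyllithium 27 (C4–Cα bond) and oxidation of the C6 alcohol that this releases.
3. 22 comes from aldehyde ester 12 and the (E)-allylbarium reagent made from chloride 19 (C6–CH2 bond); 19 is made from 4-methoxy-2-methylphenol by ortho-prenylation, silylation and allylic oxidation.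
4. 12 comes from hemiester 8 (acid to aldehyde, then one-carbon homologation); 8 comes from desymmetrisation of meso anhydride 7, whose cyclopentane (the first ring formed) is built by double alkylation of dimethyl 2,3-dimethylsuccinate.

Key step: step 18

Assumption: the alkaloid in step 5 is used as the pseudo-enantiomer that delivers hemiester 8.

**Route**

Step 1
Reactants: 1 2,3-dimethylsuccinic acid
Product: 2 dimethyl 2,3-dimethylsuccinate
Conditions: MeOH, H2SO4 (cat.), reflux
Reagents that add atoms: methanol (CO)
Why: Fischer esterification of an unhindered diacid driven by excess methanol; the diastereomer mixture of 1 is immaterial because both centres are enolised in step 2.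

Step 2
Reactants: 2 dimethyl 2,3-dimethylsuccinate; 3 1-bromo-3-chloropropane
Product: 5 dimethyl 1,2-dimethylcyclopentane-1,2-dicarboxylate (cis/trans mixture), via chloropropyl diester 4 (not isolated)
Conditions: LiN(i-Pr)2 (1.1 eq), THF, −78 °C; 3, DMPU, −78 → 0 °C; LiN(i-Pr)2 (1.3 eq), −78 → 40 °C
Reagents that add atoms: none
Why: Two successive ester-enolate C-alkylations, the first displacing the more reactive bromide and the second closing the cyclopentane by 5-exo-tet displacement of chloride, build both quaternary carbons; either ring diastereomer may form and the cis isomer is selected chemically in step 4.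

Step 3
Reactants: 5 dimethyl 1,2-dimethylcyclopentane-1,2-dicarboxylate (cis/trans mixture)
Product: 6 1,2-dimethylcyclopentane-1,2-dicarboxylic acid (cis/trans mixture)
Conditions: KOH, HOCH2CH2OH/H2O, 150 °C; then aq. HCl
Reagents that add atoms: potassium hydroxide ([K+].[OH-])
Why: Forcing saponification by acyl–oxygen cleavage is needed for the hindered tertiary esters and is safe because the molecule has no epimerisable centre and no other functional group.

Step 4
Reactants: 6 1,2-dimethylcyclopentane-1,2-dicarboxylic acid (cis/trans mixture)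
Product: 7 meso-cis-1,2-dimethylcyclopentane-1,2-dicarboxylic anhydride
Conditions: Ac2O, reflux; bulb-to-bulb distillation
Reagents that add atoms: none
Why: Dehydrative anhydride formation can give a monomeric five-membered anhydride only from the cis-diacid (a trans-fused bicyclo[3.3.0] anhydride is too strained), so distillation should deliver the meso compound and leave trans material behind as involatile oligomeric anhydride.

Step 5
Reactants: 7 meso-cis-1,2-dimethylcyclopentane-1,2-dicarboxylic anhydride
Product: 8 (1S,2R)-2-(methoxycarbonyl)-1,2-dimethylcyclopentane-1-carboxylic acid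
Conditions: quinidine or quinine (1.1 eq, the one that furnishes 8), MeOH (5 eq), PhMe, −30 → −10 °C; aq. HCl wash
Reagents that add atoms: methanol (CO)
Why: Alkaloid-mediated desymmetrising alcoholysis of a meso anhydride, in which the quinuclidine nitrogen acts as general base and steers methanol to one of the two enantiotopic carbonyl groups, should set both quaternary stereocentres at once, and the hemiester can be enriched further by crystallisation.

Step 6
Reactants: 8 (1S,2R)-2-(methoxycarbonyl)-1,2-dimethylcyclopentane-1-carboxylic acid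
Product: 10 methyl (1R,2S)-2-formyl-1,2-dimethylcyclopentane-1-carboxylate, via acid chloride 9 (not isolated)
Conditions: (COCl)2, DMF (cat.), CH2Cl2, 0 → 23 °C; evaporate; LiAlH(Ot-Bu)3 (1.1 eq), THF, −78 °C
Reagents that add atoms: none
Why: Partial reduction of an acid chloride with the bulky hydride LiAlH(Ot-Bu)3 should stop at the neopentyl aldehyde and leave the tertiary methyl ester untouched, whereas reducing the acid to the alcohol would lose the ester by lactonisation.

Step 7
Reactants: 10 methyl (1R,2S)-2-formyl-1,2-dimethylcyclopentane-1-carboxylate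
Product: 11 methyl (1R,2R)-2-(2-methoxyethenyl)-1,2-dimethylcyclopentane-1-carboxylate (E/Z mixture)
Conditions: Ph3P(CH2OMe)Cl, KN(SiMe3)2, THF, 0 °C; then 10, 0 → 23 °C
Reagents that add atoms: (methoxymethyl)triphenylphosphonium chloride (COC[P+](c1ccccc1)(c1ccccc1)c1ccccc1.[Cl-])
Why: Wittig methoxymethylenation adds the carbon that becomes C6 of the target; the small unstabilised ylide reacts with hindered aldehydes and not with the tertiary ester.

Step 8
Reactants: 11 methyl (1R,2R)-2-(2-methoxyethenyl)-1,2-dimethylcyclopentane-1-carboxylate (E/Z mixture)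
Product: 12 methyl (1R,2R)-1,2-dimethyl-2-(2-oxoethyl)cyclopentane-1-carboxylate
Conditions: 1 M HCl, THF, 23 °C
Reagents that add atoms: water (O)
Why: Acid hydrolysis of the enol ether (both olefin isomers converge) should unveil the homologated aldehyde, and no acid-labile group is present.

Step 9
Reactants: 13 4-methoxy-2-methylphenol; 14 1-bromo-3-methylbut-2-ene
Product: 15 4-methoxy-2-methyl-6-(3-methylbut-2-en-1-yl)phenol
Conditions: NaH, PhMe, 0 °C; then 14, 23 °C
Reagents that add atoms: none
Why: C-alkylation of a sodium phenoxide as a tight ion pair in a non-polar solvent goes to the ortho carbon, and C6 is the only free ortho position because C2 carries methyl and the para carbon carries methoxy.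

Step 10
Reactants: 15 4-methoxy-2-methyl-6-(3-methylbut-2-en-1-yl)phenol
Product: 16 tert-butyl[4-methoxy-2-methyl-6-(3-methylbut-2-en-1-yl)phenoxy]dimethylsilane
Conditions: TBSCl, imidazole, DMF, 40 °C
Reagents that add atoms: tert-butyldimethylsilyl chloride (CC(C)(C)[Si](C)(C)Cl)
Why: Silylation masks the acidic phenol against the organobarium, organolithium and copper hydride steps and prevents its cyclisation onto the side-chain olefin.

Step 11
Reactants: 16 tert-butyl[4-methoxy-2-methyl-6-(3-methylbut-2-en-1-yl)phenoxy]dimethylsilane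
Product: 17 (E)-4-[2-(tert-butyldimethylsilyloxy)-5-methoxy-3-methylphenyl]-2-methylbut-2-en-1-ol
Conditions: SeO2 (cat.), t-BuOOH, salicylic acid (cat.), CH2Cl2, 23 °C
Reagents that add atoms: tert-butyl hydroperoxide (CC(C)(C)OO), its oxygen relayed through SeO2 (O=[Se]=O)
Why: Allylic oxidation with SeO2 (ene reaction followed by [2,3]-sigmatropic shift) attacks the methyl group trans to the chain of a prenyl unit, which fixes the E geometry of the trisubstituted olefin required in the target.

Step 12
Reactants: 17 (E)-4-[2-(tert-butyldimethylsilyloxy)-5-methoxy-3-methylphenyl]-2-methylbut-2-en-1-ol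
Product: 19 (E)-tert-butyl[2-(4-chloro-3-methylbut-2-en-1-yl)-4-methoxy-6-methylphenoxy]dimethylsilane, via allylic mesylate 18 (not isolated)
Conditions: MsCl, 2,4,6-collidine, LiCl, DMF, 0 °C
Reagents that add atoms: lithium chloride ([Li+].[Cl-])
Why: Mesylation and SN2 displacement by chloride at the primary allylic carbon should give the chloride without allylic transposition or loss of olefin geometry.

Step 13
Reactants: 19 (E)-tert-butyl[2-(4-chloro-3-methylbut-2-en-1-yl)-4-methoxy-6-methylphenoxy]dimethylsilane; 12 methyl (1R,2R)-1,2-dimethyl-2-(2-oxoethyl)cyclopentane-1-carboxylate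
Product: 22 (4aR,7aR)-3-{(E)-4-[2-(tert-butyldimethylsilyloxy)-5-methoxy-3-methylphenyl]-2-methylbut-2-en-1-yl}-4a,7a-dimethylhexahydrocyclopenta[c]pyran-1(3H)-one (C3 epimers), via allylbarium chloride 20 (not isolated), via hydroxy ester 21 (not isolated)
Conditions: BaI2, lithium biphenylide (2 eq), THF, 23 °C; 19, −78 °C; 12, −78 °C; MeOH (quench of excess reagent), −78 → 23 °C; aq. NH4Cl
Reagents that add atoms: none
Why: Allylbarium reagents made at −78 °C add to aldehydes through the α-carbon with retention of olefin geometry, giving the linear (E)-homoallylic alkoxide, which on warming should transesterify onto the neighbouring cis ester (helped by the vicinal quaternary carbons) to close the δ-lactone; the carbinol configuration is irrelevant because it is oxidised in step 17.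

Step 14
Reactants: 23 2-methylbut-3-yn-2-ol
Product: 24 triethyl[(2-methylbut-3-yn-2-yl)oxy]silane
Conditions: TESOTf, 2,6-lutidine, CH2Cl2, −78 → 0 °C
Reagents that add atoms: triethylsilyl triflate (CC[Si](CC)(CC)OS(=O)(=O)C(F)(F)F)
Why: The silyl triflate with a hindered base silylates the tertiary alcohol cleanly and leaves the terminal alkyne untouched.

Step 15
Reactants: 24 triethyl[(2-methylbut-3-yn-2-yl)oxy]silane
Product: 26 (E)-triethyl[(4-iodo-2-methylbut-3-en-2-yl)oxy]silane, via vinylzirconocene chloride 25 (not isolated)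
Conditions: Cp2Zr(H)Cl, THF, 23 °C; then I2, 0 °C
Reagents that add atoms: iodine (II)
Why: Hydrozirconation adds H and Zr syn with the metal on the terminal carbon, and iodinolysis proceeds with retention, so the (E)-vinyl iodide should be the only isomer.

Step 16
Reactants: 26 (E)-triethyl[(4-iodo-2-methylbut-3-en-2-yl)oxy]silane; 22 the δ-lactone from step 13
Product: 28 (E)-1-[(1R,2R)-2-{(E)-6-[2-(tert-butyldimethylsilyloxy)-5-methoxy-3-methylphenyl]-2-hydroxy-4-methylhex-4-en-1-yl}-1,2-dimethylcyclopentyl]-4-methyl-4-(triethylsilyloxy)pent-2-en-1-one (carbinol epimers), via vinyllithium 27 (not isolated)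
Conditions: 26, t-BuLi (2 eq), Et2O, −78 °C; then 22, THF, −78 °C; aq. NH4Cl
Reagents that add atoms: none
Why: Iodine–lithium exchange keeps the E geometry, and the vinyllithium should add only once to the lactone carbonyl because the tetrahedral lithium lactolate persists at −78 °C and collapses on work-up to the (E)-enone and the free alcohol (in equilibrium with the six-membered lactol).

Step 17
Reactants: 28 the hydroxy enone from step 16
Product: 29 (E)-1-[(1R,2R)-2-{(E)-6-[2-(tert-butyldimethylsilyloxy)-5-methoxy-3-methylphenyl]-4-methyl-2-oxohex-4-en-1-yl}-1,2-dimethylcyclopentyl]-4-methyl-4-(triethylsilyloxy)pent-2-en-1-one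
Conditions: DMP, NaHCO3, CH2Cl2, 0 → 23 °C
Reagents that add atoms: none
Why: Dess–Martin oxidation under buffered, base-free conditions should convert the homoallylic alcohol into the β,γ-unsaturated ketone without moving the skipped olefin into conjugation and without enolising the 1,5-diketone.

Step 18
Reactants: 29 the keto-enone from step 17
Product: 31 (3aR,5R,6R,7aR)-6-{(E)-4-[2-(tert-butyldimethylsilyloxy)-5-methoxy-3-methylphenyl]-2-methylbut-2-en-1-yl}-6-hydroxy-3a,7a-dimethyl-5-[2-methyl-2-(triethylsilyloxy)propyl]octahydro-4H-inden-4-one, via copper enolate 30 (not isolated)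
Conditions: [(Ph3P)CuH]6 (0.25 eq, 1.5 eq hydride), degassed PhMe, −40 → 0 °C; aq. NH4Cl
Reagents that add atoms: none
Why: Hydride from the copper hydride cluster adds to the enone β-carbon (the CH next to the silyloxy-bearing carbon) and gives the oxygen-bound copper enolate of the C4 ketone with its double bond to C5 only, which then adds to the side-chain ketone carbon (C6) in an intramolecular aldol reaction; this is the known copper hydride reductive aldol cyclisation of keto-enones. The ring closes in the 6-(enolendo)-exo-trig mode, the new ring holding C4, C5, C6, C7, C7a and C3a. The s-cis enone enforced by the quaternary C3a gives the (Z)-enolate, so the silyloxyisobutyl group on C5 lies anti to C3a and ends equatorial, while copper bridging of the enolate oxygen and the C6 carbonyl oxygen requires the new C6–O bond to be gauche to C4, that is axial, which puts the long butenyl chain equatorial and fixes the cis relation of the C6 oxygen and the C5 substituent. Of the two such chairs open to the cis-fused bicycle, the one that keeps the C3a methyl (and not the ring methylene C3) in the pseudo-equatorial position beside the bulky phosphine-ligated enolate oxygen places the C6 oxygen on the face of the angular methyls, as the target requires; this facial preference is the selectivity the step needs most and the least certain. The regiochemical need, an enolate at C5 and none at C7 or at the allylic CH2 of the side chain (whose aldol onto C4 would give an isomeric six-membered ring), is met because no base is present, and the neutral aprotic medium should also keep the tertiary ketol from dehydration or retro-aldol cleavage and the skipped olefin out of conjugation.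

Step 19
Reactants: 31 the bis-silyl ketol from step 18
Product: 32 (3aR,5R,6R,7aR)-6-hydroxy-6-[(E)-4-(2-hydroxy-5-methoxy-3-methylphenyl)-2-methylbut-2-en-1-yl]-5-(2-hydroxy-2-methylpropyl)-3a,7a-dimethyloctahydro-4H-inden-4-one (CNP0190381.3)
Conditions: Bu4NF, AcOH (1:1), THF, 0 → 23 °C
Reagents that add atoms: none
Why: Fluoride cleaves the aryl silyl ether and the tertiary triethylsilyl ether, and the acetic acid buffer keeps the medium from becoming basic enough for retro-aldol cleavage or C5 epimerisation and from being acidic enough for dehydration or chroman formation.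

**Compound list**

1 | 2,3-dimethylsuccinic acid (commercial diastereomer mixture) | CC(C(O)=O)C(C)C(O)=O | starting material
2 | dimethyl 2,3-dimethylsuccinate | COC(=O)C(C)C(C)C(=O)OC | intermediate
3 | 1-bromo-3-chloropropane | ClCCCBr | starting material
4 | dimethyl 2-(3-chloropropyl)-2,3-dimethylsuccinate | COC(=O)C(C)C(C)(CCCCl)C(=O)OC | intermediate (not isolated)
5 | dimethyl 1,2-dimethylcyclopentane-1,2-dicarboxylate (cis/trans mixture) | COC(=O)C1(C)CCCC1(C)C(=O)OC | intermediate
6 | 1,2-dimethylcyclopentane-1,2-dicarboxylic acid (cis/trans mixture) | OC(=O)C1(C)CCCC1(C)C(O)=O | intermediate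
7 | meso-cis-1,2-dimethylcyclopentane-1,2-dicarboxylic anhydride [(3aR,6aS)-3a,6a-dimethyltetrahydro-1H-cyclopenta[c]furan-1,3-dione] | O=C1[C@@]2(C)CCC[C@@]2(C)C(=O)O1 | intermediate
8 | (1S,2R)-2-(methoxycarbonyl)-1,2-dimethylcyclopentane-1-carboxylic acid | OC(=O)[C@@]1(C)CCC[C@@]1(C)C(=O)OC | intermediate
9 | methyl (1R,2S)-2-(chlorocarbonyl)-1,2-dimethylcyclopentane-1-carboxylate | ClC(=O)[C@@]1(C)CCC[C@@]1(C)C(=O)OC | intermediate (not isolated)
10 | methyl (1R,2S)-2-formyl-1,2-dimethylcyclopentane-1-carboxylate | O=C[C@@]1(C)CCC[C@@]1(C)C(=O)OC | intermediate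
11 | methyl (1R,2R)-2-(2-methoxyethenyl)-1,2-dimethylcyclopentane-1-carboxylate (E/Z mixture) | COC=C[C@@]1(C)CCC[C@@]1(C)C(=O)OC | intermediate
12 | methyl (1R,2R)-1,2-dimethyl-2-(2-oxoethyl)cyclopentane-1-carboxylate | O=CC[C@@]1(C)CCC[C@@]1(C)C(=O)OC | intermediate
13 | 4-methoxy-2-methylphenol | COc1ccc(O)c(C)c1 | starting material
14 | 1-bromo-3-methylbut-2-ene | CC(C)=CCBr | starting material
15 | 4-methoxy-2-methyl-6-(3-methylbut-2-en-1-yl)phenol | COc1cc(C)c(O)c(CC=C(C)C)c1 | intermediate
16 | tert-butyl[4-methoxy-2-methyl-6-(3-methylbut-2-en-1-yl)phenoxy]dimethylsilane | COc1cc(C)c(O[Si](C)(C)C(C)(C)C)c(CC=C(C)C)c1 | intermediate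
17 | (E)-4-[2-(tert-butyldimethylsilyloxy)-5-methoxy-3-methylphenyl]-2-methylbut-2-en-1-ol | COc1cc(C)c(O[Si](C)(C)C(C)(C)C)c(C/C=C(\C)CO)c1 | intermediate
18 | (E)-4-[2-(tert-butyldimethylsilyloxy)-5-methoxy-3-methylphenyl]-2-methylbut-2-en-1-yl methanesulfonate | COc1cc(C)c(O[Si](C)(C)C(C)(C)C)c(C/C=C(\C)COS(C)(=O)=O)c1 | intermediate (not isolated)
19 | (E)-tert-butyl[2-(4-chloro-3-methylbut-2-en-1-yl)-4-methoxy-6-methylphenoxy]dimethylsilane | COc1cc(C)c(O[Si](C)(C)C(C)(C)C)c(C/C=C(\C)CCl)c1 | intermediate
20 | {(E)-4-[2-(tert-butyldimethylsilyloxy)-5-methoxy-3-methylphenyl]-2-methylbut-2-en-1-yl}barium chloride | COc1cc(C)c(O[Si](C)(C)C(C)(C)C)c(C/C=C(\C)C[Ba]Cl)c1 | intermediate (not isolated)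
21 | methyl (1R,2R)-2-{(E)-6-[2-(tert-butyldimethylsilyloxy)-5-methoxy-3-methylphenyl]-2-hydroxy-4-methylhex-4-en-1-yl}-1,2-dimethylcyclopentane-1-carboxylate (carbinol epimers) | COc1cc(C)c(O[Si](C)(C)C(C)(C)C)c(C/C=C(\C)CC(O)C[C@@]2(C)CCC[C@@]2(C)C(=O)OC)c1 | intermediate (not isolated)
22 | (4aR,7aR)-3-{(E)-4-[2-(tert-butyldimethylsilyloxy)-5-methoxy-3-methylphenyl]-2-methylbut-2-en-1-yl}-4a,7a-dimethylhexahydrocyclopenta[c]pyran-1(3H)-one (C3 epimers) | COc1cc(C)c(O[Si](C)(C)C(C)(C)C)c(C/C=C(\C)CC2C[C@@]3(C)CCC[C@@]3(C)C(=O)O2)c1 | intermediate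
23 | 2-methylbut-3-yn-2-ol | CC(C)(O)C#C | starting material
24 | triethyl[(2-methylbut-3-yn-2-yl)oxy]silane | CC[Si](CC)(CC)OC(C)(C)C#C | intermediate
25 | chlorobis(cyclopentadienyl)[(E)-3-methyl-3-(triethylsilyloxy)but-1-en-1-yl]zirconium | CC[Si](CC)(CC)OC(C)(C)/C=C/[Zr](Cl)(C1C=CC=C1)C1C=CC=C1 | intermediate (not isolated)
26 | (E)-triethyl[(4-iodo-2-methylbut-3-en-2-yl)oxy]silane | CC[Si](CC)(CC)OC(C)(C)/C=C/I | intermediate
27 | [(E)-3-methyl-3-(triethylsilyloxy)but-1-en-1-yl]lithium | CC[Si](CC)(CC)OC(C)(C)/C=C/[Li] | intermediate (not isolated)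
28 | (E)-1-[(1R,2R)-2-{(E)-6-[2-(tert-butyldimethylsilyloxy)-5-methoxy-3-methylphenyl]-2-hydroxy-4-methylhex-4-en-1-yl}-1,2-dimethylcyclopentyl]-4-methyl-4-(triethylsilyloxy)pent-2-en-1-one (carbinol epimers) | COc1cc(C)c(O[Si](C)(C)C(C)(C)C)c(C/C=C(\C)CC(O)C[C@@]2(C)CCC[C@@]2(C)C(=O)/C=C/C(C)(C)O[Si](CC)(CC)CC)c1 | intermediate
29 | (E)-1-[(1R,2R)-2-{(E)-6-[2-(tert-butyldimethylsilyloxy)-5-methoxy-3-methylphenyl]-4-methyl-2-oxohex-4-en-1-yl}-1,2-dimethylcyclopentyl]-4-methyl-4-(triethylsilyloxy)pent-2-en-1-one | COc1cc(C)c(O[Si](C)(C)C(C)(C)C)c(C/C=C(\C)CC(=O)C[C@@]2(C)CCC[C@@]2(C)C(=O)/C=C/C(C)(C)O[Si](CC)(CC)CC)c1 | intermediate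
30 | phosphine-ligated copper (Z)-enolate of 29 at C4/C5 (monovalent copper on the enolate oxygen) | COc1cc(C)c(O[Si](C)(C)C(C)(C)C)c(C/C=C(\C)CC(=O)C[C@@]2(C)CCC[C@@]2(C)/C(O[Cu])=C/CC(C)(C)O[Si](CC)(CC)CC)c1 | intermediate (not isolated)
31 | (3aR,5R,6R,7aR)-6-{(E)-4-[2-(tert-butyldimethylsilyloxy)-5-methoxy-3-methylphenyl]-2-methylbut-2-en-1-yl}-6-hydroxy-3a,7a-dimethyl-5-[2-methyl-2-(triethylsilyloxy)propyl]octahydro-4H-inden-4-one | COc1cc(C)c(O[Si](C)(C)C(C)(C)C)c(C/C=C(\C)C[C@@]2(O)C[C@@]3(C)CCC[C@@]3(C)C(=O)[C@@H]2CC(C)(C)O[Si](CC)(CC)CC)c1 | intermediate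
32 | (3aR,5R,6R,7aR)-6-hydroxy-6-[(E)-4-(2-hydroxy-5-methoxy-3-methylphenyl)-2-methylbut-2-en-1-yl]-5-(2-hydroxy-2-methylpropyl)-3a,7a-dimethyloctahydro-4H-inden-4-one | COc1cc(C)c(O)c(C/C=C(\C)C[C@@]2(O)C[C@@]3(C)CCC[C@@]3(C)C(=O)[C@@H]2CC(C)(C)O)c1 | target

**Step count**

Total steps: 19. Longest linear sequence: 13 steps (steps 1 to 8, then 13, 16, 17, 18 and 19).

**Steps most likely to fail**

1. Step 18. The aldol closure may show poor facial selectivity, placing the C6 oxygen on the face away from the angular methyls, or the copper enolate may be protonated before it closes and give only the conjugate-reduction product. Fallback: starting from 29, 1,4-hydrosilylation of the enone with Et3SiH and catalytic RhCl(PPh3)3 in benzene should give the isolable (Z)-triethylsilyl enol ether F1. An intramolecular Mukaiyama aldol addition of F1 onto the side-chain ketone with BF3·OEt2 in CH2Cl2 at −78 °C then closes the same C5–C6 bond through an open, non-chelated transition state, whose stereocontrol is independent of the metal bridge, and returns to the route at 31.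

2. Step 5. The doubly neopentyl anhydride may react with methanol only at temperatures where the alkaloid no longer discriminates between the two carbonyl groups, giving a hemiester of low enantiomeric purity. Fallback: starting from 7, opening with NaOMe in MeOH gives the racemic cis-hemiester F2. This is resolved by fractional crystallisation of its 1-phenylethylammonium salt F3 (the amine enantiomer chosen so that the salt of the wanted acid crystallises), and acidification with aq. HCl returns to the route at 8.

3. Step 13. The allylbarium reagent may react in part through its γ-carbon, lose olefin geometry, or be consumed by reductive dimerisation, so that the linear (E) adduct is not the main product. Fallback: starting from 19, a zinc-mediated Barbier addition to acetone (Zn, THF/aq. NH4Cl) deliberately gives the γ-adduct, the tertiary homoallylic alcohol F4. Acid-catalysed allyl transfer from F4 to aldehyde 12 (Sn(OTf)2 cat., CH2Cl2, 0 → 23 °C; 2-oxonia-Cope rearrangement through a chair with the arylmethyl group equatorial) should give the linear (E)-hydroxy ester 21 with loss of acetone. Catalytic t-BuOK in THF then closes the lactone and returns to the route at 22.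

**Further compounds**

F1 | step 18 | (Z)-triethylsilyl enol ether of the C4 ketone: tert-butyl{2-[(E)-6-{(1R,2R)-1,2-dimethyl-2-[(Z)-4-methyl-1,4-bis(triethylsilyloxy)pent-1-en-1-yl]cyclopentyl}-3-methyl-5-oxohex-2-en-1-yl]-4-methoxy-6-methylphenoxy}dimethylsilane | COc1cc(C)c(O[Si](C)(C)C(C)(C)C)c(C/C=C(\C)CC(=O)C[C@@]2(C)CCC[C@@]2(C)/C(O[Si](CC)(CC)CC)=C/CC(C)(C)O[Si](CC)(CC)CC)c1
F2 | step 5 | racemic cis-2-(methoxycarbonyl)-1,2-dimethylcyclopentane-1-carboxylic acid (both enantiomers) | OC(=O)[C@@]1(C)CCC[C@@]1(C)C(=O)OC.OC(=O)[C@]1(C)CCC[C@]1(C)C(=O)OC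
F3 | step 5 | 1-phenylethylammonium (1S,2R)-2-(methoxycarbonyl)-1,2-dimethylcyclopentane-1-carboxylate (the structure does not show the hand of the amine) | [O-]C(=O)[C@@]1(C)CCC[C@@]1(C)C(=O)OC.CC([NH3+])c1ccccc1
F4 | step 13 | 3-{[2-(tert-butyldimethylsilyloxy)-5-methoxy-3-methylphenyl]methyl}-2,4-dimethylpent-4-en-2-ol (racemic) | COc1cc(C)c(O[Si](C)(C)C(C)(C)C)c(CC(C(C)=C)C(C)(C)O)c1
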